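**Plan**

- Numbering (germacrane): ring A is the ten-membered carbocycle C1–C10; ring B is the lactone O–C6–C7–C11–C12(=O), with C13 the exocyclic methylene on C11. C8 (free OH) is homoallylic to C11=C13, which is the retron of an SE2' carbonyl allylation by a butenolide that has C7=C11 inside ring B and a metal on C13.
- Cuts, in order: C7–C8 (ring A); ring B (C12–O6 ester and C7=C11 by metathesis, C6–C7 by vinyl addition); C9–C10 (Nozaki–Hiyama–Kishi); C1=C10 (iodo-Wittig); C1 by cleaving the distal olefin of nerol.
- Forward: one linear chain from nerol, which supplies C1–C6, C15 and the (Z)-C4=C5 bond. Both acyl groups go on before ring B is made; ring B closes in step 13 and ring A last, so the key step delivers the target with its only free hydroxyl.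
- Stereochemistry: C9 by Felkin–Anh addition to bought (S)-glyceraldehyde acetonide, whose own centre is later excised as formaldehyde when C8 is released; C6 by catalytic asymmetric vinylation; the acyl centre is bought. C7 and C8 are both formed in the key step, relayed from C6 and C9.
- The (Z)-C1=C10 geometry comes from a stabilised α-iodo ylide.

Key step: step 15

Remark: commercial nerol of high (Z) purity is assumed; the oxirane centre of 3 is racemic and is destroyed in step 3.

**Route**

Step 1
Reactants: 1 nerol, (2Z)-3,7-dimethylocta-2,6-dien-1-ol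
Product: 2 neryl tert-butyldimethylsilyl ether
Conditions: TBSCl, imidazole, DMF, 0 °C to rt
Reagents that add atoms: tert-butyldimethylsilyl chloride, CC(C)(C)[Si](C)(C)Cl
Why: Standard silylation of the primary allylic alcohol masks O6 through the base, hydride and chromium steps; no stereocentre is formed.

Step 2
Reactants: 2 neryl tert-butyldimethylsilyl ether
Product: 3 6,7-epoxide of 2 (racemic at the oxirane CH)
Conditions: mCPBA (1.05 equiv), NaHCO3, CH2Cl2, −20 to 0 °C
Reagents that add atoms: mCPBA, OOC(=O)c1cccc(Cl)c1
Why: Prilezhaev epoxidation should pick the distal trisubstituted olefin, which is more electron-rich than the one bearing the allylic silyloxy group; the new centre is lost in step 3.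

Step 3
Reactants: 3 6,7-epoxide of 2
Product: 4 (4Z)-6-(tert-butyldimethylsilyloxy)-4-methylhex-4-enal
Conditions: H5IO6 (1.1 equiv), THF/H2O, 0 °C
Reagents that add atoms: none
Why: Acid-mediated epoxide hydration followed by Malaprade glycol cleavage in one pot should release the C1 aldehyde and acetone without touching the (Z)-C4=C5 bond.

Step 4
Reactants: 4 (4Z)-6-(tert-butyldimethylsilyloxy)-4-methylhex-4-enal; 5 ethyl (triphenylphosphoranylidene)acetate
Product: 7 ethyl (2Z,6Z)-8-(tert-butyldimethylsilyloxy)-2-iodo-6-methylocta-2,6-dienoate, via iodo ylide 6 (not isolated)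
Conditions: 5, N-iodosuccinimide, CH2Cl2, −20 °C; then 4, rt
Reagents that add atoms: N-iodosuccinimide, O=C1CCC(=O)N1I
Why: Wittig olefination with the α-iodinated stabilised ylide should place the ester (future C14) trans and the iodine (future bond to C9) cis to the C2 chain, which fixes the C1=C10 geometry of the target.

Step 5
Reactants: 7 ethyl (2Z,6Z)-8-(tert-butyldimethylsilyloxy)-2-iodo-6-methylocta-2,6-dienoate
Product: 8 (2Z,6Z)-8-(tert-butyldimethylsilyloxy)-2-iodo-6-methylocta-2,6-dien-1-ol
Conditions: DIBAL-H (2.2 equiv), CH2Cl2, −78 °C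
Reagents that add atoms: none
Why: DIBAL-H reduces the enoate 1,2 to the C14 allylic alcohol and leaves the vinyl iodide and its geometry intact, so the later vinyl–chromium species carries no ester that could scramble the olefin through an allenoate.

Step 6
Reactants: 8 (2Z,6Z)-8-(tert-butyldimethylsilyloxy)-2-iodo-6-methylocta-2,6-dien-1-ol; 9 (4S)-2,2-dimethyl-1,3-dioxolane-4-carbaldehyde
Product: 10 (1R,2Z,6Z)-8-(tert-butyldimethylsilyloxy)-1-[(4S)-2,2-dimethyl-1,3-dioxolan-4-yl]-2-(hydroxymethyl)-6-methylocta-2,6-dien-1-ol
Conditions: CrCl2 (5 equiv), NiCl2 (2 mol %), DMSO, rt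
Reagents that add atoms: none
Why: Nozaki–Hiyama–Kishi coupling forms C9–C10 with retention of the vinyl geometry, and Felkin–Anh (anti) addition to the α-alkoxy aldehyde should set C9 as R from the bought (S)-dioxolane centre.

Step 7
Reactants: 10 the diol from step 6; 11 (2S)-2-methylbutanoic acid
Product: 12 14-O-[(2S)-2-methylbutanoyl] ester of 10 (C9–OH free)
Conditions: 11 (1.05 equiv), DCC, DMAP (5 mol %), CH2Cl2, −20 to 0 °C
Reagents that add atoms: none
Why: Steglich esterification should take the primary allylic C14–OH well ahead of the hindered secondary C9–OH, and the low temperature and low DMAP loading protect the α-centre of the acid.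

Step 8
Reactants: 12 14-O-[(2S)-2-methylbutanoyl] ester of 10
Product: 13 9-O-acetate of 12
Conditions: Ac2O, pyridine, DMAP (cat.), CH2Cl2, 0 °C
Reagents that add atoms: acetic anhydride, CC(=O)OC(C)=O
Why: Routine acetylation of the remaining secondary alcohol installs the C9 acetate with retention.

Step 9
Reactants: 13 9-O-acetate of 12
Product: 14 C6 primary allylic alcohol (silyl group removed)
Conditions: HF·pyridine, pyridine, THF, 0 °C
Reagents that add atoms: none
Why: Buffered fluoride removes the primary allylic silyl ether while both esters and the acetonide should survive.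

Step 10
Reactants: 14 C6 primary allylic alcohol
Product: 15 (Z)-enal (C6 aldehyde)
Conditions: MnO2, CH2Cl2, rt
Reagents that add atoms: none
Why: MnO2 oxidises the allylic alcohol selectively and, as with nerol itself, should keep the (Z)-C4=C5 geometry.

Step 11
Reactants: 15 (Z)-enal
Product: 16 (S)-configured divinyl carbinol at C6 (same spatial sense as 6R of the target)
Conditions: vinylmagnesium bromide, ZnCl2 (divinylzinc made in the flask, Mg salts removed with 1,4-dioxane), (−)-DAIB (5 mol %), toluene/Et2O, 0 °C
Reagents that add atoms: vinylmagnesium bromide, C=C[Mg]Br (transferred as divinylzinc, C=C[Zn]C=C)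
Why: Amino-alcohol-catalysed enantioselective alkenylzinc addition should deliver the vinyl group to the Si face of the aldehyde, as this ligand does for dialkylzincs, setting C6; organozincs tolerate the esters.

Step 12
Reactants: 16 divinyl carbinol; 17 2-(bromomethyl)prop-2-enoic acid
Product: 18 2-(bromomethyl)acrylate ester of 16
Conditions: 17, DCC, DMAP (5 mol %), CH2Cl2, −10 °C
Reagents that add atoms: none
Why: Steglich esterification attaches C11, C12 and C13 to O6 without touching the C6 centre; the low temperature limits SN2' attack of DMAP on the allylic bromide.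

Step 13
Reactants: 18 2-(bromomethyl)acrylate ester of 16
Product: 19 (5R)-3-(bromomethyl)furan-2(5H)-one bearing the (Z,Z)-dienyl chain at C5 (ring B closed)
Conditions: second-generation Grubbs catalyst (5 mol %), 1,4-benzoquinone (10 mol %), CH2Cl2 (5 mM), 40 °C
Reagents that add atoms: none
Why: Ring-closing metathesis between the C6 vinyl group and the acrylate forms the C7=C11 bond of the five-membered butenolide with loss of ethene; the trisubstituted olefins are too hindered to compete and the allylic bromide is tolerated.

Step 14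
Reactants: 19 bromomethyl butenolide
Product: 20 α-acetoxy aldehyde (C8 aldehyde, C9 acetate, C13 bromide)
Conditions: H5IO6 (1.5 equiv), EtOAc, 0 °C to rt; used at once
Reagents that add atoms: none
Why: Periodic acid hydrolyses the terminal acetonide and cleaves the resulting glycol in one operation, excising the auxiliary centre as formaldehyde and releasing the sensitive C8 aldehyde under non-basic conditions.

Step 15
Reactants: 20 α-acetoxy aldehyde
Product: 22 target germacranolide (6R,7R,8S,9R; (2S)-2-methylbutanoate), via allylstannane 21 (not isolated)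
Conditions: Me3SnSnMe3 (1.1 equiv), Pd2(dba)3 (2.5 mol %), THF, 0 °C to rt; filtration, exchange to CH2Cl2; slow addition to BF3·OEt2 (3 equiv), CH2Cl2 (1 mM), −78 °C; pH 7 buffer at −78 °C
Reagents that add atoms: none
Why: Palladium-mediated exchange of the allylic bromide for Me3Sn at the less hindered C13 terminus gives a 2-(alkoxycarbonyl)allylstannane, and BF3 then activates the C8 aldehyde so that C7, the γ-carbon of the C13–C11=C7 unit, attacks it anti to tin in an open SE2' transition state while the double bond moves to C11=C13 and Me3Sn leaves as the fluoride. The closest known reactions are the BF3-promoted additions of 2-(alkoxycarbonyl)allylstannanes to aldehydes and the Lewis-acid allylstannane–aldehyde macrocyclisations used for ten- to fourteen-membered carbocycles. Ring A closes in a 10-exo-trig mode at the aldehyde carbon, with the C=O and the C7=C11 bond both outside the new ring, and ring B is already in place. C7 is controlled by C6: the aldehyde is tethered through C5 and only attack on the butenolide face anti to C5 gives a staggered C5–C6–C7–C8 torsion, which is the trans ring fusion. C8 is controlled by C9 through a polar Felkin–Anh arrangement (C9–OAc anti to the incoming C7, BF3 being unable to chelate), which gives the 8,9-anti and 7,8-syn array. The selectivity the step needs is at C8: a closed chair transition state (CrCl2, In or Zn) would hold the carbonyl oxygen next to C13 and favour the C8 epimer, so the open tin/BF3 manifold is chosen, and high dilution suppresses oligomers.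

**Compound list**

1 | nerol | CC(C)=CCC/C(C)=C\CO | starting material
2 | neryl tert-butyldimethylsilyl ether | CC(C)=CCC/C(C)=C\CO[Si](C)(C)C(C)(C)C | intermediate
3 | 6,7-epoxide of 2 (racemic at the oxirane CH) | CC1(C)OC1CC/C(C)=C\CO[Si](C)(C)C(C)(C)C | intermediate
4 | (4Z)-6-(tert-butyldimethylsilyloxy)-4-methylhex-4-enal | O=CCC/C(C)=C\CO[Si](C)(C)C(C)(C)C | intermediate
5 | ethyl (triphenylphosphoranylidene)acetate | CCOC(=O)C=P(c1ccccc1)(c1ccccc1)c1ccccc1 | starting material
6 | ethyl iodo(triphenylphosphoranylidene)acetate | CCOC(=O)C(I)=P(c1ccccc1)(c1ccccc1)c1ccccc1 | intermediate (not isolated)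
7 | ethyl (2Z,6Z)-8-(tert-butyldimethylsilyloxy)-2-iodo-6-methylocta-2,6-dienoate | CCOC(=O)/C(I)=C/CC/C(C)=C\CO[Si](C)(C)C(C)(C)C | intermediate
8 | (2Z,6Z)-8-(tert-butyldimethylsilyloxy)-2-iodo-6-methylocta-2,6-dien-1-ol | OC/C(I)=C/CC/C(C)=C\CO[Si](C)(C)C(C)(C)C | intermediate
9 | (4S)-2,2-dimethyl-1,3-dioxolane-4-carbaldehyde | O=C[C@@H]1COC(C)(C)O1 | starting material
10 | (1R,2Z,6Z)-8-(tert-butyldimethylsilyloxy)-1-[(4S)-2,2-dimethyl-1,3-dioxolan-4-yl]-2-(hydroxymethyl)-6-methylocta-2,6-dien-1-ol | OC/C(=C/CC/C(C)=C\CO[Si](C)(C)C(C)(C)C)[C@@H](O)[C@@H]1COC(C)(C)O1 | intermediate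
11 | (2S)-2-methylbutanoic acid | CC[C@H](C)C(=O)O | starting material
12 | 14-O-[(2S)-2-methylbutanoyl] ester of 10 | CC[C@H](C)C(=O)OC/C(=C/CC/C(C)=C\CO[Si](C)(C)C(C)(C)C)[C@@H](O)[C@@H]1COC(C)(C)O1 | intermediate
13 | 9-O-acetate of 12 | CC[C@H](C)C(=O)OC/C(=C/CC/C(C)=C\CO[Si](C)(C)C(C)(C)C)[C@@H](OC(C)=O)[C@@H]1COC(C)(C)O1 | intermediate
14 | C6 primary allylic alcohol | CC[C@H](C)C(=O)OC/C(=C/CC/C(C)=C\CO)[C@@H](OC(C)=O)[C@@H]1COC(C)(C)O1 | intermediate
15 | (Z)-enal at C6 | CC[C@H](C)C(=O)OC/C(=C/CC/C(C)=C\C=O)[C@@H](OC(C)=O)[C@@H]1COC(C)(C)O1 | intermediate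
16 | (S)-divinyl carbinol at C6 | CC[C@H](C)C(=O)OC/C(=C/CC/C(C)=C\[C@@H](O)C=C)[C@@H](OC(C)=O)[C@@H]1COC(C)(C)O1 | intermediate
17 | 2-(bromomethyl)prop-2-enoic acid | C=C(CBr)C(=O)O | starting material
18 | 2-(bromomethyl)acrylate ester of 16 | CC[C@H](C)C(=O)OC/C(=C/CC/C(C)=C\[C@@H](OC(=O)C(=C)CBr)C=C)[C@@H](OC(C)=O)[C@@H]1COC(C)(C)O1 | intermediate
19 | (5R)-3-(bromomethyl)butenolide with acetonide | CC[C@H](C)C(=O)OC/C(=C/CC/C(C)=C\[C@H]2OC(=O)C(CBr)=C2)[C@@H](OC(C)=O)[C@@H]1COC(C)(C)O1 | intermediate
20 | (5R)-3-(bromomethyl)butenolide with C8 aldehyde and (9R)-acetate | CC[C@H](C)C(=O)OC/C(=C/CC/C(C)=C\[C@H]2OC(=O)C(CBr)=C2)[C@@H](OC(C)=O)C=O | intermediate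
21 | (5R)-3-[(trimethylstannyl)methyl]butenolide with C8 aldehyde | CC[C@H](C)C(=O)OC/C(=C/CC/C(C)=C\[C@H]2OC(=O)C(C[Sn](C)(C)C)=C2)[C@@H](OC(C)=O)C=O | intermediate (not isolated)
22 | target, (6R,7R,8S,9R)-9-acetoxy-8-hydroxy-14-[(2S)-2-methylbutanoyloxy]germacra-1(10)Z,4Z,11(13)-trien-12,6-olide | C=C1C(=O)O[C@@H]2/C=C(/C)CC/C=C(/COC(=O)[C@@H](C)CC)[C@@H](OC(C)=O)[C@@H](O)[C@@H]12 | target

**Count and risks**

Total steps: 15. Longest linear sequence: 15 (from nerol).

Steps most likely to fail:

1. Step 15. The closure may lose facial control at the aldehyde (reaction through a closed tin- or palladium-bound array instead of the open one), and the tin exchange may be eroded by allyl–allyl coupling, by oligomerisation, or by acetyl migration from O9 to O8. Fallback: from 20 the ring would be closed by a chromium Barbier allylation of the Nozaki–Hiyama–Kishi type (CrCl2, THF, high dilution), whose chair transition state is expected to give mainly the C8 epimer of the target F1. Mitsunobu inversion of F1 with chloroacetic acid (PPh3, DIAD, toluene, 0 °C) would give the 8-chloroacetate of the target F2. Thiourea and NaHCO3 in EtOH would then remove the chloroacetyl group in the presence of the acetate, and the route is rejoined at 22.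

2. Step 11. The vinyl transfer may proceed with poor enantioselectivity, and the (Z)-enal may isomerise to the (E)-enal before addition. Fallback: from 15, catalytic asymmetric alkynylation with (trimethylsilyl)acetylene (Me2Zn, the ProPhenol enantiomer that adds to the Si face, toluene, 0 °C) would give the silylated propargylic alcohol F3. TBAF buffered with AcOH would give the terminal alkyne F4. Semihydrogenation (H2, Pd/CaCO3 poisoned with Pb(OAc)2, quinoline) would return the route to 16.

3. Step 6. Facial selectivity at the aldehyde may be low, giving a mixture at C9. Fallback: the mixture is taken through step 7, and from 12 (as a C9-epimer mixture) Dess–Martin periodinane would give the enone F5. Corey–Bakshi–Shibata reduction ((R)-Me-CBS, catecholborane, toluene, −78 °C; alkenyl as the large group) would set C9 under reagent control and return the route to 12; epimerisation of the dioxolane centre in F5 is harmless because that centre is excised in step 14.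

Further compounds
F1 | step 15 | C8 epimer of the target (8R) | C=C1C(=O)O[C@@H]2/C=C(/C)CC/C=C(/COC(=O)[C@@H](C)CC)[C@@H](OC(C)=O)[C@H](O)[C@@H]12
F2 | step 15 | 8-O-chloroacetate of the target | C=C1C(=O)O[C@@H]2/C=C(/C)CC/C=C(/COC(=O)[C@@H](C)CC)[C@@H](OC(C)=O)[C@@H](OC(=O)CCl)[C@@H]12
F3 | step 11 | silylated propargylic alcohol at C6 | CC[C@H](C)C(=O)OC/C(=C/CC/C(C)=C\[C@@H](O)C#C[Si](C)(C)C)[C@@H](OC(C)=O)[C@@H]1COC(C)(C)O1
F4 | step 11 | terminal propargylic alcohol at C6 | CC[C@H](C)C(=O)OC/C(=C/CC/C(C)=C\[C@@H](O)C#C)[C@@H](OC(C)=O)[C@@H]1COC(C)(C)O1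
F5 | step 6 | C9 enone | CC[C@H](C)C(=O)OC/C(=C/CC/C(C)=C\CO[Si](C)(C)C(C)(C)C)C(=O)[C@@H]1COC(C)(C)O1
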